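**Retrosynthetic overview**
- Last C–C bond is C7–C8: anti-aldol of the α′-lithium dienolate of an (S)-2-chloro-4-silyloxy-4-[(Z)-octenyl]cyclopentenone with methyl (5S,6R)-5,6-diacetoxy-7-oxoheptanoate, then 7-O-acetylation and desilylation.
- Chlorocyclopentenone ⇐ cyclopentenone (nucleophilic epoxidation, then HCl) ⇐ acyclic 1,4-keto-aldehyde by intramolecular aldol condensation (C10–C11 bond).
- Keto-aldehyde ⇐ Sharpless epoxide of a 2-substituted allylic alcohol (sets C12), opened by a heptynyl alane; methallyl → methyl ketone, alkyne → Z-alkene.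
- Aldehyde ⇐ L-tartrate acetonide (C5, C6); C1–C3 by Giese addition to methyl acrylate.
- Ring order: the only ring (cyclopentenone) is closed in the ring fragment (step 9) before fragment union (step 21).

Assumption: prostaglandin numbering (C1 = ester carbon … C20) is used in the explanations; building blocks that supply skeleton carbons are numbered as reactants; the ~90–95 % ee expected from the Sharpless step is upgraded when diastereomers are separated after fragment union.

**Ring fragment**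

Step 1
Reactants: 1 prop-2-yn-1-ol; 2 (2-methylprop-2-en-1-yl)magnesium chloride
Product: 4 4-methyl-2-methylidenepent-4-en-1-ol, via chloromagnesium (2Z)-3-(chloromagnesio)-2-(2-methylprop-2-en-1-yl)prop-2-en-1-olate 3 (not isolated)
Conditions: 2 (3 equiv), CuI (5 mol %), THF, 0 °C → rt; aq. NH4Cl
Reagents that add atoms: none
Why: Alkoxide-directed anti-carbomagnesiation (allylmagnesiation) of the propargylic alcohol puts the methallyl group on C2 and the chelated vinyl–Mg bond is protonated on work-up; no stereocentre is formed.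

Step 2
Reactants: 4 4-methyl-2-methylidenepent-4-en-1-ol
Product: 5 [(2S)-2-(2-methylprop-2-en-1-yl)oxiran-2-yl]methanol
Conditions: Ti(Oi-Pr)4 (10 mol %), L-(+)-DIPT (12 mol %), t-BuOOH (2 equiv), 4 Å MS, CH2Cl2, −20 °C
Reagents that add atoms: tert-butyl hydroperoxide, CC(C)(C)OO
Why: Sharpless asymmetric epoxidation reacts only at the allylic-alcohol alkene, and L-(+)-tartrate delivers oxygen to the face that gives the (S)-epoxide (same sense as (S)-glycidol), which fixes C12.

Step 3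
Reactants: 5 [(2S)-2-(2-methylprop-2-en-1-yl)oxiran-2-yl]methanol; 6 hept-1-yne
Product: 9 (2R)-2-(2-methylprop-2-en-1-yl)dec-4-yne-1,2-diol, via lithium hept-1-yn-1-ide 7 (not isolated), via diethyl(hept-1-yn-1-yl)aluminium 8 (not isolated)
Conditions: 6 (3 equiv), n-BuLi, toluene, 0 °C; Et2AlCl; then 5, 0 °C → rt; Rochelle salt work-up
Reagents that add atoms: none
Why: Alkynylalane opening of the 2,3-epoxy alcohol is an aluminium-alkoxide-assisted SN2 at the unhindered CH2 terminus, so the quaternary centre is untouched (the descriptor changes to R only through CIP priorities).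

Step 4
Reactants: 9 (2R)-2-(2-methylprop-2-en-1-yl)dec-4-yne-1,2-diol
Product: 10 (2R)-2-(2-methylprop-2-en-1-yl)-1,2-bis[(triethylsilyl)oxy]dec-4-yne
Conditions: TESOTf (2.5 equiv), 2,6-lutidine, CH2Cl2, −78 → 0 °C
Reagents that add atoms: triethylsilyl trifluoromethanesulfonate, CC[Si](CC)(CC)OS(=O)(=O)C(F)(F)F
Why: Silyl triflate silylation protects both the primary and the hindered tertiary alcohol, which blocks periodate diol cleavage and later retro-aldol.

Step 5
Reactants: 10 (2R)-2-(2-methylprop-2-en-1-yl)-1,2-bis[(triethylsilyl)oxy]dec-4-yne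
Product: 12 (4S)-4-[(triethylsilyl)oxy]-4-{[(triethylsilyl)oxy]methyl}dodec-6-yn-2-one, via (4S)-2-methyl-4-[(triethylsilyl)oxy]-4-{[(triethylsilyl)oxy]methyl}dodec-6-yne-1,2-diol 11 (not isolated)
Conditions: OsO4 (2 mol %), NaIO4 (4 equiv), 2,6-lutidine, dioxane/H2O 3:1, rt
Reagents that add atoms: osmium tetroxide, O=[Os](=O)(=O)=O; sodium periodate, [Na+].[O-]I(=O)(=O)=O
Why: Lemieux–Johnson cleavage (dihydroxylation then periodate) converts the 1,1-disubstituted alkene into the methyl ketone, and OsO4 leaves the internal alkyne alone.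

Step 6
Reactants: 12 (4S)-4-[(triethylsilyl)oxy]-4-{[(triethylsilyl)oxy]methyl}dodec-6-yn-2-one
Product: 13 (4S,6Z)-4-[(triethylsilyl)oxy]-4-{[(triethylsilyl)oxy]methyl}dodec-6-en-2-one
Conditions: H2 (1 atm), Lindlar catalyst, quinoline, EtOAc, rt
Reagents that add atoms: none
Why: Lindlar semihydrogenation adds H2 syn on poisoned Pd and stops at the (Z)-alkene (C14=C15).

Step 7
Reactants: 13 (4S,6Z)-4-[(triethylsilyl)oxy]-4-{[(triethylsilyl)oxy]methyl}dodec-6-en-2-one
Product: 14 (4S,6Z)-4-(hydroxymethyl)-4-[(triethylsilyl)oxy]dodec-6-en-2-one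
Conditions: HF·pyridine, pyridine, THF, 0 °C
Reagents that add atoms: none
Why: Buffered fluoride desilylation cleaves the unhindered primary TES ether much faster than the tertiary one (the product equilibrates with its cyclic hemiketal).

Step 8
Reactants: 14 (4S,6Z)-4-(hydroxymethyl)-4-[(triethylsilyl)oxy]dodec-6-en-2-one
Product: 15 (2S,4Z)-2-(2-oxopropyl)-2-[(triethylsilyl)oxy]dec-4-enal
Conditions: Dess–Martin periodinane, NaHCO3, CH2Cl2, 0 °C → rt
Reagents that add atoms: none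
Why: Dess–Martin oxidation drains the hemiketal/hydroxy-ketone equilibrium to the aldehyde, which has a quaternary α-carbon and cannot epimerise.

Step 9
Reactants: 15 (2S,4Z)-2-(2-oxopropyl)-2-[(triethylsilyl)oxy]dec-4-enal
Product: 17 (4S)-4-[(2Z)-oct-2-en-1-yl]-4-[(triethylsilyl)oxy]cyclopent-2-en-1-one, via (4S)-3-hydroxy-4-[(2Z)-oct-2-en-1-yl]-4-[(triethylsilyl)oxy]cyclopentan-1-one 16 (not isolated)
Conditions: piperidine (0.3 equiv), AcOH (0.3 equiv), 4 Å MS, toluene, 60 °C
Reagents that add atoms: none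
Why: Intramolecular aldol condensation of the 1,4-keto-aldehyde: the aldehyde has no α-H and can only accept, only the methyl-side enamine/enol closes a five-membered ring (C10–C11), and the ketol dehydrates to the enone while the mild amine/acid buffer limits β-elimination of the silyloxy group; C12 is untouched.

Step 10
Reactants: 17 (4S)-4-[(2Z)-oct-2-en-1-yl]-4-[(triethylsilyl)oxy]cyclopent-2-en-1-one
Product: 18 (4S)-4-[(2Z)-oct-2-en-1-yl]-4-[(triethylsilyl)oxy]-6-oxabicyclo[3.1.0]hexan-2-one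
Conditions: 30 % H2O2, NaOH (0.2 equiv), MeOH, 0 °C
Reagents that add atoms: hydrogen peroxide, OO
Why: Weitz–Scheffer nucleophilic epoxidation attacks only the electron-poor enone and not the isolated Z-alkene; the epoxide configuration is irrelevant because both carbons become sp2 in the next step.

Step 11
Reactants: 18 (4S)-4-[(2Z)-oct-2-en-1-yl]-4-[(triethylsilyl)oxy]-6-oxabicyclo[3.1.0]hexan-2-one
Product: 20 (4S)-2-chloro-4-hydroxy-4-[(2Z)-oct-2-en-1-yl]cyclopent-2-en-1-one, via (4S)-2-chloro-3-hydroxy-4-[(2Z)-oct-2-en-1-yl]-4-[(triethylsilyl)oxy]cyclopentan-1-one 19 (not isolated)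
Conditions: conc. HCl, THF, 0 °C → rt
Reagents that add atoms: hydrogen chloride, Cl
Why: Chloride opens the α,β-epoxy ketone by SN2 at the carbonyl-activated α-carbon (the β-carbon is neopentyl), the chlorohydrin dehydrates under acid to the 2-chloro-enone, and the aqueous acid also cleaves the TES ether.

Step 12
Reactants: 20 (4S)-2-chloro-4-hydroxy-4-[(2Z)-oct-2-en-1-yl]cyclopent-2-en-1-one
Product: 21 (4S)-2-chloro-4-[(2Z)-oct-2-en-1-yl]-4-[(trimethylsilyl)oxy]cyclopent-2-en-1-one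
Conditions: TMSCl, imidazole, DMF, 0 °C → rt
Reagents that add atoms: chlorotrimethylsilane, C[Si](C)(C)Cl
Why: Silylation masks the tertiary alcohol with the smallest silyl group, so that the C12 alkyl chain, not the oxygen substituent, is the larger group flanking the enolate in step 21.

**Side-chain aldehyde**

Step 13
Reactants: 22 dimethyl (4R,5R)-2,2-dimethyl-1,3-dioxolane-4,5-dicarboxylate
Product: 23 [(4S,5S)-2,2-dimethyl-1,3-dioxolane-4,5-diyl]dimethanol
Conditions: LiAlH4, THF, 0 °C → reflux; Fieser work-up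
Reagents that add atoms: none
Why: Hydride reduction of both esters leaves the two tartrate stereocentres (future C5 and C6) untouched.

Step 14
Reactants: 23 [(4S,5S)-2,2-dimethyl-1,3-dioxolane-4,5-diyl]dimethanol
Product: 24 {(4S,5S)-5-[(benzyloxy)methyl]-2,2-dimethyl-1,3-dioxolan-4-yl}methanol
Conditions: NaH (1.0 equiv), BnBr (1.0 equiv), Bu4NI (cat.), THF, 0 °C → rt
Reagents that add atoms: benzyl bromide, BrCc1ccccc1
Why: Williamson mono-etherification of the C2-symmetric diol gives one product whichever hydroxyl reacts.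

Step 15
Reactants: 24 {(4S,5S)-5-[(benzyloxy)methyl]-2,2-dimethyl-1,3-dioxolan-4-yl}methanol
Product: 25 (4S,5R)-4-[(benzyloxy)methyl]-5-(iodomethyl)-2,2-dimethyl-1,3-dioxolane
Conditions: I2, PPh3, imidazole, toluene, rt
Reagents that add atoms: iodine, II
Why: Garegg–Samuelsson (Appel-type) iodination of the primary alcohol does not touch the ring stereocentres (descriptor change is CIP only).

Step 16
Reactants: 25 (4S,5R)-4-[(benzyloxy)methyl]-5-(iodomethyl)-2,2-dimethyl-1,3-dioxolane; 26 methyl acrylate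
Product: 27 methyl 4-{(4S,5S)-5-[(benzyloxy)methyl]-2,2-dimethyl-1,3-dioxolan-4-yl}butanoate
Conditions: Bu3SnH (slow addition), AIBN (cat.), 26 (5 equiv), benzene, 80 °C
Reagents that add atoms: none
Why: Giese radical conjugate addition of the primary alkyl radical to the acrylate installs C1–C3 as the methyl ester in one step without touching the stereocentres.

Step 17
Reactants: 27 methyl 4-{(4S,5S)-5-[(benzyloxy)methyl]-2,2-dimethyl-1,3-dioxolan-4-yl}butanoate
Product: 28 methyl (5S,6S)-7-(benzyloxy)-5,6-dihydroxyheptanoate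
Conditions: TsOH·H2O (0.2 equiv), MeOH, 40 °C; NaHCO3 before concentration
Reagents that add atoms: none
Why: Acid-catalysed transacetalisation in methanol removes the acetonide while the large excess of MeOH keeps the δ-hydroxy ester open (no δ-lactone), provided the acid is neutralised before evaporation.

Step 18
Reactants: 28 methyl (5S,6S)-7-(benzyloxy)-5,6-dihydroxyheptanoate
Product: 29 methyl (5S,6S)-5,6-bis(acetyloxy)-7-(benzyloxy)heptanoate
Conditions: Ac2O, pyridine, DMAP (cat.), CH2Cl2, 0 °C → rt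
Reagents that add atoms: acetic anhydride, CC(=O)OC(C)=O
Why: DMAP-catalysed acetylation installs the final C5 and C6 acetates and removes any lactonisation risk.

Step 19
Reactants: 29 methyl (5S,6S)-5,6-bis(acetyloxy)-7-(benzyloxy)heptanoate
Product: 30 methyl (5S,6S)-5,6-bis(acetyloxy)-7-hydroxyheptanoate
Conditions: H2 (1 atm), 10 % Pd/C, EtOAc, rt
Reagents that add atoms: none
Why: Neutral hydrogenolysis of the benzyl ether frees the C7 alcohol without base, which limits 6→7 acetyl migration (the product is used at once).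

Step 20
Reactants: 30 methyl (5S,6S)-5,6-bis(acetyloxy)-7-hydroxyheptanoate
Product: 31 methyl (5S,6R)-5,6-bis(acetyloxy)-7-oxoheptanoate
Conditions: Dess–Martin periodinane, NaHCO3, CH2Cl2, 0 °C → rt; used crude
Reagents that add atoms: none
Why: Dess–Martin oxidation is non-basic, so the α-acetoxy aldehyde neither epimerises at C6 nor loses the β-acetate (6R is a CIP change only).

**Fragment union and end game**

Step 21
Reactants: 21 (4S)-2-chloro-4-[(2Z)-oct-2-en-1-yl]-4-[(trimethylsilyl)oxy]cyclopent-2-en-1-one; 31 methyl (5S,6R)-5,6-bis(acetyloxy)-7-oxoheptanoate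
Product: 33 methyl (5S,6S,7R)-5,6-bis(acetyloxy)-7-{(1R,2S)-4-chloro-2-[(2Z)-oct-2-en-1-yl]-5-oxo-2-[(trimethylsilyl)oxy]cyclopent-3-en-1-yl}-7-hydroxyheptanoate, via lithium (3S)-5-chloro-3-[(2Z)-oct-2-en-1-yl]-3-[(trimethylsilyl)oxy]cyclopenta-1,4-dien-1-olate 32 (not isolated)
Conditions: LDA (1.1 equiv), THF, −78 °C, 30 min; 31 (1.3 equiv), −78 °C; AcOH quench at −78 °C
Reagents that add atoms: none
Why: Kinetic lithium-enolate aldol addition through a Zimmerman–Traxler chair: only C8 can be deprotonated, the aldehyde should approach anti to the C12 octenyl chain (sets 8R), and the ring-locked E-enolate gives the 7,8-anti adduct (sets 7R); α-oxygenated aldehydes are expected to bias E-enolates only weakly, so the enolate should control and the tartrate-derived C5/C6 are carried in unchanged (diastereomers are separated here, and any acetyl-migrated isomers converge in step 22).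

Step 22
Reactants: 33 methyl (5S,6S,7R)-5,6-bis(acetyloxy)-7-{(1R,2S)-4-chloro-2-[(2Z)-oct-2-en-1-yl]-5-oxo-2-[(trimethylsilyl)oxy]cyclopent-3-en-1-yl}-7-hydroxyheptanoate
Product: 34 methyl (5S,6R,7R)-5,6,7-tris(acetyloxy)-7-{(1R,2S)-4-chloro-2-[(2Z)-oct-2-en-1-yl]-5-oxo-2-[(trimethylsilyl)oxy]cyclopent-3-en-1-yl}heptanoate
Conditions: Ac2O, pyridine, CH2Cl2, 0 °C (no DMAP)
Reagents that add atoms: acetic anhydride, CC(=O)OC(C)=O
Why: Pyridine-mediated acetylation of the secondary 7-OH at low temperature without DMAP avoids E1cB loss of the β-acetoxy group; no stereocentre changes.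

Step 23
Reactants: 34 methyl (5S,6R,7R)-5,6,7-tris(acetyloxy)-7-{(1R,2S)-4-chloro-2-[(2Z)-oct-2-en-1-yl]-5-oxo-2-[(trimethylsilyl)oxy]cyclopent-3-en-1-yl}heptanoate
Product: 35 punaglandin 2, methyl (5S,6R,7R)-5,6,7-tris(acetyloxy)-7-{(1R,2S)-4-chloro-2-hydroxy-2-[(2Z)-oct-2-en-1-yl]-5-oxocyclopent-3-en-1-yl}heptanoate
Conditions: HF·pyridine, pyridine, THF, 0 °C
Reagents that add atoms: none
Why: Mildly acidic fluoride desilylation removes the tertiary TMS ether without the base that would eliminate the 7-acetate or the conditions that would cleave the esters.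

**Compound list**
1 | prop-2-yn-1-ol | C#CCO | starting material
2 | (2-methylprop-2-en-1-yl)magnesium chloride | CC(=C)C[Mg]Cl | starting material
3 | chloromagnesium (2Z)-3-(chloromagnesio)-2-(2-methylprop-2-en-1-yl)prop-2-en-1-olate | Cl[Mg]/C=C(/CC(C)=C)CO[Mg]Cl | intermediate
4 | 4-methyl-2-methylidenepent-4-en-1-ol | CC(=C)CC(=C)CO | intermediate
5 | [(2S)-2-(2-methylprop-2-en-1-yl)oxiran-2-yl]methanol | CC(=C)C[C@]1(CO)CO1 | intermediate
6 | hept-1-yne | CCCCCC#C | starting material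
7 | lithium hept-1-yn-1-ide | [Li]C#CCCCCC | intermediate
8 | diethyl(hept-1-yn-1-yl)aluminium | CC[Al](CC)C#CCCCCC | intermediate
9 | (2R)-2-(2-methylprop-2-en-1-yl)dec-4-yne-1,2-diol | CCCCCC#CC[C@@](CC(C)=C)(O)CO | intermediate
10 | (2R)-2-(2-methylprop-2-en-1-yl)-1,2-bis[(triethylsilyl)oxy]dec-4-yne | CCCCCC#CC[C@@](CC(C)=C)(O[Si](CC)(CC)CC)CO[Si](CC)(CC)CC | intermediate
11 | (4S)-2-methyl-4-[(triethylsilyl)oxy]-4-{[(triethylsilyl)oxy]methyl}dodec-6-yne-1,2-diol (C2 epimers) | CCCCCC#CC[C@@](CC(C)(O)CO)(O[Si](CC)(CC)CC)CO[Si](CC)(CC)CC | intermediate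
12 | (4S)-4-[(triethylsilyl)oxy]-4-{[(triethylsilyl)oxy]methyl}dodec-6-yn-2-one | CCCCCC#CC[C@@](CC(C)=O)(O[Si](CC)(CC)CC)CO[Si](CC)(CC)CC | intermediate
13 | (4S,6Z)-4-[(triethylsilyl)oxy]-4-{[(triethylsilyl)oxy]methyl}dodec-6-en-2-one | CCCCC/C=C\C[C@@](CC(C)=O)(O[Si](CC)(CC)CC)CO[Si](CC)(CC)CC | intermediate
14 | (4S,6Z)-4-(hydroxymethyl)-4-[(triethylsilyl)oxy]dodec-6-en-2-one | CCCCC/C=C\C[C@@](CC(C)=O)(O[Si](CC)(CC)CC)CO | intermediate
15 | (2S,4Z)-2-(2-oxopropyl)-2-[(triethylsilyl)oxy]dec-4-enal | CCCCC/C=C\C[C@@](CC(C)=O)(O[Si](CC)(CC)CC)C=O | intermediate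
16 | (4S)-3-hydroxy-4-[(2Z)-oct-2-en-1-yl]-4-[(triethylsilyl)oxy]cyclopentan-1-one (C3 epimers) | CCCCC/C=C\C[C@@]1(O[Si](CC)(CC)CC)C(O)CC(=O)C1 | intermediate
17 | (4S)-4-[(2Z)-oct-2-en-1-yl]-4-[(triethylsilyl)oxy]cyclopent-2-en-1-one | CCCCC/C=C\C[C@@]1(O[Si](CC)(CC)CC)C=CC(=O)C1 | intermediate
18 | (4S)-4-[(2Z)-oct-2-en-1-yl]-4-[(triethylsilyl)oxy]-6-oxabicyclo[3.1.0]hexan-2-one (epoxide diastereomers) | CCCCC/C=C\C[C@@]1(O[Si](CC)(CC)CC)C2OC2C(=O)C1 | intermediate
19 | (4S)-2-chloro-3-hydroxy-4-[(2Z)-oct-2-en-1-yl]-4-[(triethylsilyl)oxy]cyclopentan-1-one (trans-chlorohydrin) | CCCCC/C=C\C[C@@]1(O[Si](CC)(CC)CC)C(O)C(Cl)C(=O)C1 | intermediate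
20 | (4S)-2-chloro-4-hydroxy-4-[(2Z)-oct-2-en-1-yl]cyclopent-2-en-1-one | CCCCC/C=C\C[C@@]1(O)C=C(Cl)C(=O)C1 | intermediate
21 | (4S)-2-chloro-4-[(2Z)-oct-2-en-1-yl]-4-[(trimethylsilyl)oxy]cyclopent-2-en-1-one | CCCCC/C=C\C[C@@]1(O[Si](C)(C)C)C=C(Cl)C(=O)C1 | intermediate
22 | dimethyl (4R,5R)-2,2-dimethyl-1,3-dioxolane-4,5-dicarboxylate (dimethyl 2,3-O-isopropylidene-L-tartrate) | COC(=O)[C@@H]1OC(C)(C)O[C@H]1C(=O)OC | starting material
23 | [(4S,5S)-2,2-dimethyl-1,3-dioxolane-4,5-diyl]dimethanol | OC[C@@H]1OC(C)(C)O[C@H]1CO | intermediate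
24 | {(4S,5S)-5-[(benzyloxy)methyl]-2,2-dimethyl-1,3-dioxolan-4-yl}methanol | c1ccccc1COC[C@@H]1OC(C)(C)O[C@H]1CO | intermediate
25 | (4S,5R)-4-[(benzyloxy)methyl]-5-(iodomethyl)-2,2-dimethyl-1,3-dioxolane | c1ccccc1COC[C@@H]1OC(C)(C)O[C@H]1CI | intermediate
26 | methyl acrylate | C=CC(=O)OC | starting material
27 | methyl 4-{(4S,5S)-5-[(benzyloxy)methyl]-2,2-dimethyl-1,3-dioxolan-4-yl}butanoate | c1ccccc1COC[C@@H]1OC(C)(C)O[C@H]1CCCC(=O)OC | intermediate
28 | methyl (5S,6S)-7-(benzyloxy)-5,6-dihydroxyheptanoate | c1ccccc1COC[C@H](O)[C@@H](O)CCCC(=O)OC | intermediate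
29 | methyl (5S,6S)-5,6-bis(acetyloxy)-7-(benzyloxy)heptanoate | c1ccccc1COC[C@H](OC(C)=O)[C@@H](OC(C)=O)CCCC(=O)OC | intermediate
30 | methyl (5S,6S)-5,6-bis(acetyloxy)-7-hydroxyheptanoate | OC[C@H](OC(C)=O)[C@@H](OC(C)=O)CCCC(=O)OC | intermediate
31 | methyl (5S,6R)-5,6-bis(acetyloxy)-7-oxoheptanoate | O=C[C@H](OC(C)=O)[C@@H](OC(C)=O)CCCC(=O)OC | intermediate
32 | lithium (3S)-5-chloro-3-[(2Z)-oct-2-en-1-yl]-3-[(trimethylsilyl)oxy]cyclopenta-1,4-dien-1-olate | CCCCC/C=C\C[C@@]1(O[Si](C)(C)C)C=C(Cl)C(O[Li])=C1 | intermediate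
33 | methyl (5S,6S,7R)-5,6-bis(acetyloxy)-7-{(1R,2S)-4-chloro-2-[(2Z)-oct-2-en-1-yl]-5-oxo-2-[(trimethylsilyl)oxy]cyclopent-3-en-1-yl}-7-hydroxyheptanoate | CCCCC/C=C\C[C@@]1(O[Si](C)(C)C)C=C(Cl)C(=O)[C@@H]1[C@@H](O)[C@H](OC(C)=O)[C@H](CCCC(=O)OC)OC(C)=O | intermediate
34 | methyl (5S,6R,7R)-5,6,7-tris(acetyloxy)-7-{(1R,2S)-4-chloro-2-[(2Z)-oct-2-en-1-yl]-5-oxo-2-[(trimethylsilyl)oxy]cyclopent-3-en-1-yl}heptanoate | CCCCC/C=C\C[C@@]1(O[Si](C)(C)C)C=C(Cl)C(=O)[C@@H]1[C@@H](OC(C)=O)[C@H](OC(C)=O)[C@H](CCCC(=O)OC)OC(C)=O | intermediate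
35 | punaglandin 2, methyl (5S,6R,7R)-5,6,7-tris(acetyloxy)-7-{(1R,2S)-4-chloro-2-hydroxy-2-[(2Z)-oct-2-en-1-yl]-5-oxocyclopent-3-en-1-yl}heptanoate | CCCCC/C=C\C[C@@]1(O)C=C(Cl)C(=O)[C@@H]1[C@@H](OC(C)=O)[C@H](OC(C)=O)[C@H](CCCC(=O)OC)OC(C)=O | target

**Totals**
Total step count: 23 (ring fragment 12, aldehyde 8, union and end game 3).
Longest linear sequence: 15 steps (steps 1–12, then 21–23), which is 15/23 of the total.

**Three steps most likely to fail**

Step 21 (fragment aldol). The face selectivity at C8, the anti/syn ratio and the weak bias of the α-acetoxy aldehyde are all unproven, and the aldehyde can be enolised. The fallback sets out from 20 and uses an alkoxide-directed aldol. Compound 20 is treated with LDA (2.2 equiv, THF, −78 °C) to give the dilithio alkoxide–dienolate. The C12 lithium alkoxide binds the incoming aldehyde 31 and delivers it to the oxygen-bearing face, giving methyl (5S,6S,7R)-5,6-bis(acetyloxy)-7-{(1R,2S)-4-chloro-2-hydroxy-2-[(2Z)-oct-2-en-1-yl]-5-oxocyclopent-3-en-1-yl}-7-hydroxyheptanoate F1. Ac2O/pyridine at 0 °C acetylates only the secondary 7-OH (the tertiary 12-OH is inert), and the route comes back directly at target 35, with steps 12 and 23 no longer needed.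

Step 9 (ring-closing aldol condensation). The amine/acid conditions may cause β-elimination of the silyloxy group or fail to engage the hindered aldehyde. The fallback sets out from 15 and runs the ring closure as a regiodefined boron aldol addition. Bu2BOTf/i-Pr2NEt (CH2Cl2, −78 °C) enolises the methyl ketone on the CH3 side, and the boron enolate adds to the aldehyde to give ketol 16, now isolated after buffered oxidative work-up. MsCl/Et3N (0 °C) converts 16 into (2S)-2-[(2Z)-oct-2-en-1-yl]-4-oxo-2-[(triethylsilyl)oxy]cyclopentyl methanesulfonate F2. DBU then eliminates the mesylate and the route comes back at 17.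

Step 11 (epoxy ketone to chloro-enone). The epoxide may open at the wrong carbon or rearrange in acid, or the chlorohydrin may not dehydrate. The fallback sets out from 17 and avoids the epoxide. Johnson iodination (I2, pyridine, CH2Cl2; inert to the isolated alkene) gives (4S)-2-iodo-4-[(2Z)-oct-2-en-1-yl]-4-[(triethylsilyl)oxy]cyclopent-2-en-1-one F3. Copper-mediated halogen exchange (CuCl, DMF, 100 °C) gives (4S)-2-chloro-4-[(2Z)-oct-2-en-1-yl]-4-[(triethylsilyl)oxy]cyclopent-2-en-1-one F4. HF·pyridine cleaves the TES ether and the route comes back at 20.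

**Further compounds**
F1 | step 21 | methyl (5S,6S,7R)-5,6-bis(acetyloxy)-7-{(1R,2S)-4-chloro-2-hydroxy-2-[(2Z)-oct-2-en-1-yl]-5-oxocyclopent-3-en-1-yl}-7-hydroxyheptanoate | CCCCC/C=C\C[C@@]1(O)C=C(Cl)C(=O)[C@@H]1[C@@H](O)[C@H](OC(C)=O)[C@H](CCCC(=O)OC)OC(C)=O
F2 | step 9 | (2S)-2-[(2Z)-oct-2-en-1-yl]-4-oxo-2-[(triethylsilyl)oxy]cyclopentyl methanesulfonate | CCCCC/C=C\C[C@@]1(O[Si](CC)(CC)CC)C(OS(C)(=O)=O)CC(=O)C1
F3 | step 11 | (4S)-2-iodo-4-[(2Z)-oct-2-en-1-yl]-4-[(triethylsilyl)oxy]cyclopent-2-en-1-one | CCCCC/C=C\C[C@@]1(O[Si](CC)(CC)CC)C=C(I)C(=O)C1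
F4 | step 11 | (4S)-2-chloro-4-[(2Z)-oct-2-en-1-yl]-4-[(triethylsilyl)oxy]cyclopent-2-en-1-one | CCCCC/C=C\C[C@@]1(O[Si](CC)(CC)CC)C=C(Cl)C(=O)C1
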